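## Retrosynthetic overview
1. The last skeletal bond is the aryl ether O7–C1', made by Mitsunobu union of isofraxidin with an acetonide-masked C10 side-chain alcohol. Acetonide hydrolysis ends the synthesis.
2. The 4-methylpent-3-enyl tail is traced back to an allyl group (hydroboration, oxidation, isopropylidene Wittig).
3. The key C3'–C4' bond comes from an intermolecular, chelation-controlled Hosomi–Sakurai carbonyl allylation of an (R)-α-benzyloxy methyl ketone with allyltrimethylsilane/TiCl4, which sets the tertiary carbinol. C2' comes from the D-glycerate chiral pool.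
4. Isofraxidin comes from syringol by MOM protection, directed ortho-lithiation/borylation/oxidation, Mg-mediated ortho-formylation and Wittig olefination–lactonisation.
5. Rings: the benzene ring is bought. A temporary dioxolane is closed in step 9, the pyranone ring (the only target ring that is built) is closed in step 16, and the dioxolane is opened in step 19.

Assumption: the SMILES encodes the (2'R,3'R) threo diol (side chain numbered C1' to C8' from the ether carbon), and compounds 1, 7 and 16 are bought.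

## Route

Step 1
Reactants: 1 methyl (R)-2,2-dimethyl-1,3-dioxolane-4-carboxylate
Product: 2 methyl (R)-2,3-dihydroxypropanoate
Conditions: AcOH/H2O 7:3, rt, 18 h; toluene azeotrope
Reagents that add atoms: none
Why: Acid-catalysed acetal hydrolysis frees the diol and leaves the methyl ester and the chiral-pool stereocentre (future C2', R) untouched.

Step 2
Reactants: 2 methyl (R)-2,3-dihydroxypropanoate
Product: 3 methyl (R)-3-[(tert-butyldiphenylsilyl)oxy]-2-hydroxypropanoate
Conditions: TBDPSCl (1.05 equiv), imidazole (2 equiv), CH2Cl2, 0 °C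
Reagents that add atoms: tert-butyldiphenylsilyl chloride, CC(C)(C)[Si](Cl)(c1ccccc1)c1ccccc1
Why: In this selective silyl ether protection the bulky chlorosilane reacts only at the primary hydroxyl, and the resulting silyl ether is a non-chelating group for step 6.

Step 3
Reactants: 3 methyl (R)-3-[(tert-butyldiphenylsilyl)oxy]-2-hydroxypropanoate
Product: 4 methyl (R)-2-(benzyloxy)-3-[(tert-butyldiphenylsilyl)oxy]propanoate
Conditions: BnOC(=NH)CCl3 (1.5 equiv), TfOH (5 mol%), cyclohexane/CH2Cl2 2:1, 0 °C to rt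
Reagents that add atoms: benzyl 2,2,2-trichloroacetimidate, N=C(OCc1ccccc1)C(Cl)(Cl)Cl
Why: Acid-catalysed trichloroacetimidate benzylation avoids base, so neither enolisation of the α-alkoxy ester nor silyl migration can occur.

Step 4
Reactants: 4 methyl (R)-2-(benzyloxy)-3-[(tert-butyldiphenylsilyl)oxy]propanoate
Product: 5 (R)-2-(benzyloxy)-3-[(tert-butyldiphenylsilyl)oxy]-N-methoxy-N-methylpropanamide
Conditions: MeNH(OMe)·HCl (1.6 equiv), iPrMgCl (3.2 equiv), THF, −20 to 0 °C
Reagents that add atoms: N,O-dimethylhydroxylamine hydrochloride, CNOC.Cl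
Why: Weinreb amide formation by magnesium-amide aminolysis of the ester is fast at low temperature and leaves the α-stereocentre intact.

Step 5
Reactants: 5 (R)-2-(benzyloxy)-3-[(tert-butyldiphenylsilyl)oxy]-N-methoxy-N-methylpropanamide
Product: 6 (R)-3-(benzyloxy)-4-[(tert-butyldiphenylsilyl)oxy]butan-2-one
Conditions: MeMgBr (1.5 equiv), THF, −78 to 0 °C; aq NH4Cl
Reagents that add atoms: methylmagnesium bromide, C[Mg]Br
Why: In the Weinreb ketone synthesis the N-methoxy amide takes up only one equivalent of Grignard reagent, so the methyl ketone forms without over-addition.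

Step 6
Reactants: 6 (R)-3-(benzyloxy)-4-[(tert-butyldiphenylsilyl)oxy]butan-2-one, 7 allyltrimethylsilane
Product: 8 (2R,3R)-2-(benzyloxy)-1-[(tert-butyldiphenylsilyl)oxy]-3-methylhex-5-en-3-ol
Conditions: TiCl4 (1.1 equiv), CH2Cl2, −78 °C, 10 min; then 7 (2.5 equiv), −78 °C, 3 h; sat. aq NaHCO3
Reagents that add atoms: none
Why: In this Hosomi–Sakurai carbonyl allylation under Cram chelate control, TiCl4 ties the ketone oxygen and the α-benzyloxy oxygen into a five-membered chelate, and the allylsilane attacks the face bearing the C2' hydrogen, anti to CH2OTBDPS, which sets C3' as R (threo to C2').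

Step 7
Reactants: 8 (2R,3R)-2-(benzyloxy)-1-[(tert-butyldiphenylsilyl)oxy]-3-methylhex-5-en-3-ol
Product: 10 (4R,5R)-5-(benzyloxy)-6-[(tert-butyldiphenylsilyl)oxy]-4-methylhexane-1,4-diol, via B-alkyl-9-BBN adduct 9 (not isolated)
Conditions: 9-BBN (2.5 equiv), THF, 0 °C to rt; then 3 M NaOH, 30% H2O2, 0 °C to rt
Reagents that add atoms: hydrogen peroxide, OO
Why: In the Brown hydroboration–oxidation 9-BBN adds anti-Markovnikov to the monosubstituted alkene, and the C–B bond is oxidised to the primary alcohol without touching either stereocentre.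

Step 8
Reactants: 10 (4R,5R)-5-(benzyloxy)-6-[(tert-butyldiphenylsilyl)oxy]-4-methylhexane-1,4-diol
Product: 11 (4R,5R)-6-[(tert-butyldiphenylsilyl)oxy]-4-methylhexane-1,4,5-triol
Conditions: H2 (1 atm), 10% Pd/C, EtOH, rt
Reagents that add atoms: none
Why: Catalytic hydrogenolysis of the benzyl ether is placed here because the molecule holds no C=C bond at this stage, and the silyl ether is inert to it.

Step 9
Reactants: 11 (4R,5R)-6-[(tert-butyldiphenylsilyl)oxy]-4-methylhexane-1,4,5-triol
Product: 12 3-[(4R,5R)-5-{[(tert-butyldiphenylsilyl)oxy]methyl}-2,2,4-trimethyl-1,3-dioxolan-4-yl]propan-1-ol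
Conditions: Me2C(OMe)2 (3 equiv), p-TsOH·H2O (2 mol%), acetone, 0 °C to rt; Et3N quench, aqueous work-up
Reagents that add atoms: 2,2-dimethoxypropane, COC(C)(C)OC
Why: Acid-catalysed transketalisation closes the five-membered dioxolane over the vicinal secondary/tertiary diol far more readily than a seven-membered ring to the primary hydroxyl, and any mixed ketal at that hydroxyl is lost on aqueous work-up.

Step 10
Reactants: 12 3-[(4R,5R)-5-{[(tert-butyldiphenylsilyl)oxy]methyl}-2,2,4-trimethyl-1,3-dioxolan-4-yl]propan-1-ol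
Product: 13 3-[(4R,5R)-5-{[(tert-butyldiphenylsilyl)oxy]methyl}-2,2,4-trimethyl-1,3-dioxolan-4-yl]propanal
Conditions: TEMPO (10 mol%), PhI(OAc)2 (1.1 equiv), CH2Cl2, rt
Reagents that add atoms: none
Why: The TEMPO/PhI(OAc)2 oxoammonium oxidation stops cleanly at the aldehyde and tolerates the acetonide and the silyl ether.

Step 11
Reactants: 13 3-[(4R,5R)-5-{[(tert-butyldiphenylsilyl)oxy]methyl}-2,2,4-trimethyl-1,3-dioxolan-4-yl]propanal
Product: 14 tert-butyl{[(4R,5R)-2,2,5-trimethyl-5-(4-methylpent-3-en-1-yl)-1,3-dioxolan-4-yl]methoxy}diphenylsilane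
Conditions: iPrPPh3I (1.6 equiv), n-BuLi (1.5 equiv), THF, 0 °C; then 13, −78 °C to rt
Reagents that add atoms: isopropyltriphenylphosphonium iodide, CC(C)[P+](c1ccccc1)(c1ccccc1)c1ccccc1.[I-]
Why: Wittig olefination with the non-stabilised isopropylidene ylide gives the trisubstituted alkene, and the symmetric terminus means there is no E/Z issue.

Step 12
Reactants: 14 tert-butyl{[(4R,5R)-2,2,5-trimethyl-5-(4-methylpent-3-en-1-yl)-1,3-dioxolan-4-yl]methoxy}diphenylsilane
Product: 15 [(4R,5R)-2,2,5-trimethyl-5-(4-methylpent-3-en-1-yl)-1,3-dioxolan-4-yl]methanol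
Conditions: TBAF (1.2 equiv), THF, 0 °C to rt
Reagents that add atoms: none
Why: Fluoride-mediated desilylation is driven by the strong Si–F bond and leaves the acetonide and the alkene untouched.

Step 13
Reactants: 16 2,6-dimethoxyphenol (syringol)
Product: 17 1,3-dimethoxy-2-(methoxymethoxy)benzene
Conditions: MOMCl (1.5 equiv), iPr2NEt (2 equiv), CH2Cl2, 0 °C to rt
Reagents that add atoms: chloromethyl methyl ether, COCCl
Why: O-alkylation of the phenol (MOM acetal protection) marks the future 7-oxygen with a group that survives organolithium and base and is removable beside methyl ethers.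

Step 14
Reactants: 17 1,3-dimethoxy-2-(methoxymethoxy)benzene
Product: 20 2,4-dimethoxy-3-(methoxymethoxy)phenol, via aryllithium 18 (not isolated), via dimethyl arylboronate 19 (not isolated)
Conditions: n-BuLi (1.2 equiv), TMEDA, THF, 0 °C to rt; B(OMe)3 (1.5 equiv), −78 °C to rt; AcOH, 30% H2O2, 0 °C to rt
Reagents that add atoms: hydrogen peroxide, OO
Why: Directed ortho-metalation can only occur next to one of the two equivalent methoxy groups, and borylation followed by oxidative boron-to-oxygen aryl migration turns that position into the phenol.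

Step 15
Reactants: 20 2,4-dimethoxy-3-(methoxymethoxy)phenol
Product: 21 2-hydroxy-3,5-dimethoxy-4-(methoxymethoxy)benzaldehyde
Conditions: MgCl2 (2 equiv), Et3N (4 equiv), (CH2O)n (6 equiv), MeCN, reflux; 1 M HCl work-up at 0 °C
Reagents that add atoms: paraformaldehyde (as formaldehyde), C=O
Why: The MgCl2/Et3N-mediated Casnati–Skattebøl ortho-formylation delivers formaldehyde only to the one free position ortho to the phenol oxygen, and a second equivalent of formaldehyde accepts the hydride.

Step 16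
Reactants: 21 2-hydroxy-3,5-dimethoxy-4-(methoxymethoxy)benzaldehyde
Product: 23 6,8-dimethoxy-7-(methoxymethoxy)-2H-chromen-2-one, via ethyl (E)-cinnamate 22 (not isolated)
Conditions: Ph3P=CHCO2Et (1.3 equiv), PhNEt2, reflux (about 215 °C), N2, 3 h
Reagents that add atoms: ethyl (triphenylphosphoranylidene)acetate, CCOC(=O)C=P(c1ccccc1)(c1ccccc1)c1ccccc1
Why: Wittig olefination with the stabilised ylide gives the ortho-hydroxycinnamate, which at reflux undergoes E-to-Z isomerisation and lactonisation to close the pyranone ring.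

Step 17
Reactants: 23 6,8-dimethoxy-7-(methoxymethoxy)-2H-chromen-2-one
Product: 24 7-hydroxy-6,8-dimethoxy-2H-chromen-2-one (isofraxidin)
Conditions: 3 M aq HCl, THF, 50 °C
Reagents that add atoms: none
Why: Acid-catalysed acetal hydrolysis removes the MOM group only, since the methyl ethers and the coumarin lactone are stable to dilute acid.

Step 18
Reactants: 15 [(4R,5R)-2,2,5-trimethyl-5-(4-methylpent-3-en-1-yl)-1,3-dioxolan-4-yl]methanol, 24 isofraxidin
Product: 25 6,8-dimethoxy-7-{[(4R,5R)-2,2,5-trimethyl-5-(4-methylpent-3-en-1-yl)-1,3-dioxolan-4-yl]methoxy}-2H-chromen-2-one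
Conditions: PPh3 (1.5 equiv), DIAD (1.5 equiv), THF, 0 °C to 40 °C
Reagents that add atoms: none
Why: In the Mitsunobu etherification the acidic 7-hydroxycoumarin (pKa about 7 to 8) displaces the activated primary alcohol at the non-stereogenic C1', so both stereocentres are carried over unchanged.

Step 19
Reactants: 25 6,8-dimethoxy-7-{[(4R,5R)-2,2,5-trimethyl-5-(4-methylpent-3-en-1-yl)-1,3-dioxolan-4-yl]methoxy}-2H-chromen-2-one
Product: 26 7-{[(2R,3R)-2,3-dihydroxy-3,7-dimethyloct-6-en-1-yl]oxy}-6,8-dimethoxy-2H-chromen-2-one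
Conditions: AcOH/H2O 4:1, 45 °C
Reagents that add atoms: none
Why: Mild acid-catalysed acetal hydrolysis cleaves C–O bonds only at the ketal carbon, so both carbinol configurations are retained, and the acid is too weak to protonate the trisubstituted alkene.

## Compound list
1 | methyl (R)-2,2-dimethyl-1,3-dioxolane-4-carboxylate | COC(=O)[C@H]1COC(C)(C)O1 | starting material
2 | methyl (R)-2,3-dihydroxypropanoate | OC[C@@H](O)C(=O)OC | intermediate
3 | methyl (R)-3-[(tert-butyldiphenylsilyl)oxy]-2-hydroxypropanoate | CC(C)(C)[Si](c1ccccc1)(c1ccccc1)OC[C@@H](O)C(=O)OC | intermediate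
4 | methyl (R)-2-(benzyloxy)-3-[(tert-butyldiphenylsilyl)oxy]propanoate | CC(C)(C)[Si](c1ccccc1)(c1ccccc1)OC[C@@H](OCc1ccccc1)C(=O)OC | intermediate
5 | (R)-2-(benzyloxy)-3-[(tert-butyldiphenylsilyl)oxy]-N-methoxy-N-methylpropanamide | CC(C)(C)[Si](c1ccccc1)(c1ccccc1)OC[C@@H](OCc1ccccc1)C(=O)N(C)OC | intermediate
6 | (R)-3-(benzyloxy)-4-[(tert-butyldiphenylsilyl)oxy]butan-2-one | CC(C)(C)[Si](c1ccccc1)(c1ccccc1)OC[C@@H](OCc1ccccc1)C(C)=O | intermediate
7 | allyltrimethylsilane | C=CC[Si](C)(C)C | starting material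
8 | (2R,3R)-2-(benzyloxy)-1-[(tert-butyldiphenylsilyl)oxy]-3-methylhex-5-en-3-ol | CC(C)(C)[Si](c1ccccc1)(c1ccccc1)OC[C@@H](OCc1ccccc1)[C@](C)(O)CC=C | intermediate
9 | 9-[(4R,5R)-5-(benzyloxy)-6-[(tert-butyldiphenylsilyl)oxy]-4-hydroxy-4-methylhexyl]-9-borabicyclo[3.3.1]nonane (not isolated) | CC(C)(C)[Si](c1ccccc1)(c1ccccc1)OC[C@@H](OCc1ccccc1)[C@](C)(O)CCCB1C2CCCC1CCC2 | intermediate
10 | (4R,5R)-5-(benzyloxy)-6-[(tert-butyldiphenylsilyl)oxy]-4-methylhexane-1,4-diol | CC(C)(C)[Si](c1ccccc1)(c1ccccc1)OC[C@@H](OCc1ccccc1)[C@](C)(O)CCCO | intermediate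
11 | (4R,5R)-6-[(tert-butyldiphenylsilyl)oxy]-4-methylhexane-1,4,5-triol | CC(C)(C)[Si](c1ccccc1)(c1ccccc1)OC[C@@H](O)[C@](C)(O)CCCO | intermediate
12 | 3-[(4R,5R)-5-{[(tert-butyldiphenylsilyl)oxy]methyl}-2,2,4-trimethyl-1,3-dioxolan-4-yl]propan-1-ol | CC(C)(C)[Si](c1ccccc1)(c1ccccc1)OC[C@H]1OC(C)(C)O[C@]1(C)CCCO | intermediate
13 | 3-[(4R,5R)-5-{[(tert-butyldiphenylsilyl)oxy]methyl}-2,2,4-trimethyl-1,3-dioxolan-4-yl]propanal | CC(C)(C)[Si](c1ccccc1)(c1ccccc1)OC[C@H]1OC(C)(C)O[C@]1(C)CCC=O | intermediate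
14 | tert-butyl{[(4R,5R)-2,2,5-trimethyl-5-(4-methylpent-3-en-1-yl)-1,3-dioxolan-4-yl]methoxy}diphenylsilane | CC(C)(C)[Si](c1ccccc1)(c1ccccc1)OC[C@H]1OC(C)(C)O[C@]1(C)CCC=C(C)C | intermediate
15 | [(4R,5R)-2,2,5-trimethyl-5-(4-methylpent-3-en-1-yl)-1,3-dioxolan-4-yl]methanol | OC[C@H]1OC(C)(C)O[C@]1(C)CCC=C(C)C | intermediate
16 | 2,6-dimethoxyphenol (syringol) | COc1cccc(OC)c1O | starting material
17 | 1,3-dimethoxy-2-(methoxymethoxy)benzene | COCOc1c(OC)cccc1OC | intermediate
18 | [2,4-dimethoxy-3-(methoxymethoxy)phenyl]lithium (not isolated) | COCOc1c(OC)ccc([Li])c1OC | intermediate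
19 | dimethyl [2,4-dimethoxy-3-(methoxymethoxy)phenyl]boronate (not isolated) | COCOc1c(OC)ccc(B(OC)OC)c1OC | intermediate
20 | 2,4-dimethoxy-3-(methoxymethoxy)phenol | COCOc1c(OC)ccc(O)c1OC | intermediate
21 | 2-hydroxy-3,5-dimethoxy-4-(methoxymethoxy)benzaldehyde | COCOc1c(OC)cc(C=O)c(O)c1OC | intermediate
22 | ethyl (E)-3-[2-hydroxy-3,5-dimethoxy-4-(methoxymethoxy)phenyl]acrylate (not isolated) | CCOC(=O)/C=C/c1cc(OC)c(OCOC)c(OC)c1O | intermediate
23 | 6,8-dimethoxy-7-(methoxymethoxy)-2H-chromen-2-one | COCOc1c(OC)cc2ccc(=O)oc2c1OC | intermediate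
24 | 7-hydroxy-6,8-dimethoxy-2H-chromen-2-one (isofraxidin) | COc1cc2ccc(=O)oc2c(OC)c1O | intermediate
25 | 6,8-dimethoxy-7-{[(4R,5R)-2,2,5-trimethyl-5-(4-methylpent-3-en-1-yl)-1,3-dioxolan-4-yl]methoxy}-2H-chromen-2-one | COc1cc2ccc(=O)oc2c(OC)c1OC[C@H]3OC(C)(C)O[C@]3(C)CCC=C(C)C | intermediate
26 | 7-{[(2R,3R)-2,3-dihydroxy-3,7-dimethyloct-6-en-1-yl]oxy}-6,8-dimethoxy-2H-chromen-2-one | COc1cc2ccc(=O)oc2c(OC)c1OC[C@@H](O)[C@](C)(O)CCC=C(C)C | target

## Step count and risk
Total step count: 19.
Longest linear sequence: 14 steps (steps 1 to 12, then 18 and 19). The isofraxidin branch is 5 steps (13 to 17).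

**Step 6.** The weakly nucleophilic allylsilane may add too slowly to the hindered chelated ketone at −78 °C. Warming would erode the diastereoselectivity and endanger the benzyl ether.
The fallback sets out from 6 and comes back at 8.
- The same TiCl4 chelate of 6 is intercepted at −78 °C in CH2Cl2 by the much more nucleophilic ketene silyl acetal tert-butyl[(1-methoxyvinyl)oxy]dimethylsilane.
- This is a chelation-controlled intermolecular Mukaiyama aldol addition with attack on the same face. It gives methyl (3R,4R)-4-(benzyloxy)-5-[(tert-butyldiphenylsilyl)oxy]-3-hydroxy-3-methylpentanoate F1.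
- iBu2AlH (2.2 equiv, CH2Cl2, −78 °C) takes the ester down to (3R,4R)-4-(benzyloxy)-5-[(tert-butyldiphenylsilyl)oxy]-3-hydroxy-3-methylpentanal F2.
- Non-basic methylenation (Zn, CH2Br2, TiCl4, THF/CH2Cl2, 0 °C to rt) then supplies the third carbon and gives 8. It is chosen because a basic ylide could trigger retro-aldol cleavage of the tertiary aldol.

**Step 16.** At about 215 °C the MOM acetal may be lost, the electron-rich phenol may tar, or E-to-Z isomerisation may stay incomplete.
The fallback sets out from 21 and comes back at 23.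
- Knoevenagel condensation of 21 with Meldrum's acid (piperidinium acetate cat., EtOH, 78 °C) closes the lactone directly. It gives 6,8-dimethoxy-7-(methoxymethoxy)-2-oxo-2H-chromene-3-carboxylic acid F3.
- Protodecarboxylation with Ag2CO3 (10 mol%) and AcOH (5 mol%) in DMSO at 120 °C then gives 23.

**Step 18.** The phenol is flanked by two methoxy groups and the alcohol is β-branched next to a quaternary carbon. The Mitsunobu coupling may therefore stall, and the hydrazide may be alkylated instead.
The fallback sets out from 15 and comes back at 25.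
- The alcohol is isolated as a sulfonate (TsCl, Et3N, DMAP, CH2Cl2, 0 °C), [(4R,5R)-2,2,5-trimethyl-5-(4-methylpent-3-en-1-yl)-1,3-dioxolan-4-yl]methyl 4-methylbenzenesulfonate F4.
- F4 is then displaced by the caesium phenoxide of 24 (Cs2CO3, DMF, 80 °C) in a Williamson ether synthesis to give 25.

## Further compounds
F1 | step 6 | methyl (3R,4R)-4-(benzyloxy)-5-[(tert-butyldiphenylsilyl)oxy]-3-hydroxy-3-methylpentanoate | CC(C)(C)[Si](c1ccccc1)(c1ccccc1)OC[C@@H](OCc1ccccc1)[C@](C)(O)CC(=O)OC
F2 | step 6 | (3R,4R)-4-(benzyloxy)-5-[(tert-butyldiphenylsilyl)oxy]-3-hydroxy-3-methylpentanal | CC(C)(C)[Si](c1ccccc1)(c1ccccc1)OC[C@@H](OCc1ccccc1)[C@](C)(O)CC=O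
F3 | step 16 | 6,8-dimethoxy-7-(methoxymethoxy)-2-oxo-2H-chromene-3-carboxylic acid | COCOc1c(OC)cc2cc(C(=O)O)c(=O)oc2c1OC
F4 | step 18 | [(4R,5R)-2,2,5-trimethyl-5-(4-methylpent-3-en-1-yl)-1,3-dioxolan-4-yl]methyl 4-methylbenzenesulfonate | Cc1ccc(cc1)S(=O)(=O)OC[C@H]2OC(C)(C)O[C@]2(C)CCC=C(C)C
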